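**Plan**

- Retrosynthetic cuts: the three MOM acetals; C8–C(1,1-dimethylallyl) (aromatic Claisen shift from O7); C5–O and C7–O (two SNAr steps on a 5,7-difluoroflavone); O1–C8a (ring C, intramolecular SNAr); C3–C4 (enolate C-acylation); C5'–prenyl (Negishi coupling).
- Forward order: ring B is a purchased bromocatechol ester that is protected, prenylated and converted to an α-(methoxymethoxy)methyl ketone; ring A arrives as 2,4,6-trifluorobenzoyl chloride; ring C closes in step 6; the C7 and C5 fluorines are then exchanged for oxygen and the C8 side chain is delivered from O7.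
- Enabling feature: the O1–C8a aryl ether of ring C lies ortho to the C4 carbonyl on ring A, so a 2-fluoroaryl ketone can accept the enolate oxygen, while O5 and O7 map onto the two other fluorines of a 2,4,6-trifluorophenyl group.
- Stereochemistry: the target has no stereocentre and no stereogenic alkene. The constitution of the side chains comes from linear-selective coupling (prenyl at C5') and from the allyl inversion of the [3,3] shift (1,1-dimethylallyl at C8).

Key step: step 6

Remark: diketone 9 is drawn in its keto form; its C2 centre is racemic, labile through the enol, and disappears on cyclisation. Compounds 1, 3, 8 and 11 and the reagents named are assumed to be catalogue chemicals.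

**Route**

Step 1
Reactants: 1 methyl 3-bromo-4,5-dihydroxybenzoate
Product: 2 methyl 3-bromo-4,5-bis(methoxymethoxy)benzoate
Conditions: MOMCl, i-Pr2NEt, CH2Cl2, 0 °C → reflux
Reagents that add atoms: chloromethyl methyl ether, COCCl
Why: O-alkylation of both catechol hydroxyls (MOM ether formation) under amine base leaves the ester and the aryl bromide untouched and installs acetals that should survive every basic, organometallic and thermal step up to the final acidic release.

Step 2
Reactants: 2 methyl 3-bromo-4,5-bis(methoxymethoxy)benzoate; 3 1-bromo-3-methylbut-2-ene (prenyl bromide)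
Product: 5 methyl 3,4-bis(methoxymethoxy)-5-(3-methylbut-2-enyl)benzoate, via prenylzinc bromide 4 (not isolated)
Conditions: 3, Zn dust, LiCl, THF, 0 °C → rt; then 2, Pd(OAc)2 (2 mol %), CPhos (4 mol %), THF, rt
Reagents that add atoms: none
Why: Negishi cross-coupling of an aryl bromide with prenylzinc bromide under zerovalent palladium carrying the biaryl phosphine CPhos is known to give the linear prenyl arene because reductive elimination outruns allyl transposition, and the organozinc tolerates the methyl ester at room temperature.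

Step 3
Reactants: 5 methyl 3,4-bis(methoxymethoxy)-5-(3-methylbut-2-enyl)benzoate
Product: 6 N-methoxy-N-methyl-3,4-bis(methoxymethoxy)-5-(3-methylbut-2-enyl)benzamide
Conditions: MeNHOMe·HCl, i-PrMgCl, THF, −20 → 0 °C
Reagents that add atoms: N,O-dimethylhydroxylamine hydrochloride, CNOC.Cl
Why: Direct aminolysis of the methyl ester by the chloromagnesium amide formed in the flask (Weinreb amide formation) is a standard exchange that runs below 0 °C, where the MOM acetals and the prenyl group are inert.

Step 4
Reactants: 6 N-methoxy-N-methyl-3,4-bis(methoxymethoxy)-5-(3-methylbut-2-enyl)benzamide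
Product: 7 1-[3,4-bis(methoxymethoxy)-5-(3-methylbut-2-enyl)phenyl]-2-(methoxymethoxy)ethanone
Conditions: Bu3SnCH2OMOM, n-BuLi, THF, −78 °C; then 6, −78 °C; aq. NH4Cl
Reagents that add atoms: tributyl[(methoxymethoxy)methyl]stannane, CCCC[Sn](CCCC)(CCCC)COCOC
Why: Tin–lithium exchange gives (methoxymethoxy)methyllithium, whose addition to the Weinreb amide stops at the chelated tetrahedral adduct and releases the α-alkoxy ketone only on quench (Weinreb ketone synthesis), so no tertiary alcohol should form.

Step 5
Reactants: 7 1-[3,4-bis(methoxymethoxy)-5-(3-methylbut-2-enyl)phenyl]-2-(methoxymethoxy)ethanone; 8 2,4,6-trifluorobenzoyl chloride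
Product: 9 1-[3,4-bis(methoxymethoxy)-5-(3-methylbut-2-enyl)phenyl]-2-(methoxymethoxy)-3-(2,4,6-trifluorophenyl)propane-1,3-dione
Conditions: LiN(SiMe3)2 (2.1 equiv), THF, −78 °C; then 8, −78 → −30 °C; AcOH quench at −78 °C
Reagents that add atoms: none
Why: Claisen-type C-acylation of a preformed lithium enolate by an aroyl chloride is expected because the chelated enolate of the α-alkoxy ketone reacts at carbon in THF at low temperature, the second equivalent of base stores the more acidic diketone as its enolate, and the cold acidic quench returns 9 before fluoride displacement can begin.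

Step 6
Reactants: 9 1-[3,4-bis(methoxymethoxy)-5-(3-methylbut-2-enyl)phenyl]-2-(methoxymethoxy)-3-(2,4,6-trifluorophenyl)propane-1,3-dione
Product: 10 5,7-difluoro-3-(methoxymethoxy)-2-[3,4-bis(methoxymethoxy)-5-(3-methylbut-2-enyl)phenyl]chromen-4-one
Conditions: K2CO3 (dry), DMF, rt → 50 °C
Reagents that add atoms: none
Why: K2CO3 removes the doubly activated C2 proton of 9, and the enolate oxygen on the ring B carbonyl carbon adds to a fluorine-bearing carbon ortho to the aryl ketone, giving a Meisenheimer complex stabilised by that ketone and the two other fluorines; loss of fluoride then forms the O1–C8a bond and restores the aromaticity of ring A (addition–elimination SNAr). The closest known reaction type is the base-mediated cyclisation of 1-(2-fluoroaryl)-1,3-diketones to chromones and flavones. Ring C closes in a 6-exo-trig mode, the attacked arene π bond (C8a=C8) lying outside the new ring. No stereocentre is formed, and the labile C2 centre of 9 becomes sp2. The step needs oxygen rather than carbon attack and a single site of substitution: carbon attack would have to close a four-membered ring, the para fluorine is out of reach of the tethered oxygen, and the two ortho fluorines are equivalent by the symmetry of the 2,4,6-trifluorophenyl group, so only one chromone can form. The surviving C5 and C7 fluorines remain activated by the new C4 carbonyl for the later oxygen introduction, and dry carbonate in DMF should avoid retro-Claisen cleavage of the diketone.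

Step 7
Reactants: 10 5,7-difluoro-3-(methoxymethoxy)-2-[3,4-bis(methoxymethoxy)-5-(3-methylbut-2-enyl)phenyl]chromen-4-one; 11 3-methylbut-2-en-1-ol
Product: 12 5-fluoro-3-(methoxymethoxy)-7-(3-methylbut-2-enyloxy)-2-[3,4-bis(methoxymethoxy)-5-(3-methylbut-2-enyl)phenyl]chromen-4-one
Conditions: 11 (1.1 equiv), NaH, 15-crown-5, DMF, −20 → 0 °C
Reagents that add atoms: none
Why: Intermolecular SNAr by the prenyl alkoxide should occur at the less hindered C7 fluorine para to the carbonyl, because with the sodium ion sequestered by the crown ether in DMF no cation bridge to the C4 carbonyl can steer the nucleophile to the peri C5 fluorine, and the new aryl ether lowers the reactivity of the remaining fluorine enough to stop at monosubstitution.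

Step 8
Reactants: 12 5-fluoro-3-(methoxymethoxy)-7-(3-methylbut-2-enyloxy)-2-[3,4-bis(methoxymethoxy)-5-(3-methylbut-2-enyl)phenyl]chromen-4-one
Product: 14 5-hydroxy-3-(methoxymethoxy)-7-(3-methylbut-2-enyloxy)-2-[3,4-bis(methoxymethoxy)-5-(3-methylbut-2-enyl)phenyl]chromen-4-one, via 5-[2-(methylsulfonyl)ethoxy]flavone 13 (not isolated)
Conditions: MeSO2CH2CH2OH, NaH (excess), DMF, 0 °C → rt; aq. NH4Cl
Reagents that add atoms: 2-(methylsulfonyl)ethanol, CS(=O)(=O)CCO
Why: A second SNAr at the C5 fluorine ortho to the carbonyl by the alkoxide of 2-(methylsulfonyl)ethanol is followed in the same flask by base-induced β-elimination of methyl vinyl sulfone (E1cB), a known hydroxide-surrogate sequence that should unveil the chelated 5-OH while the prenyl ether and the MOM acetals stay intact.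

Step 9
Reactants: 14 5-hydroxy-3-(methoxymethoxy)-7-(3-methylbut-2-enyloxy)-2-[3,4-bis(methoxymethoxy)-5-(3-methylbut-2-enyl)phenyl]chromen-4-one
Product: 15 5,7-dihydroxy-3-(methoxymethoxy)-8-(2-methylbut-3-en-2-yl)-2-[3,4-bis(methoxymethoxy)-5-(3-methylbut-2-enyl)phenyl]chromen-4-one
Conditions: PhNEt2, 185 °C, sealed tube, Ar; stopped at full conversion of 14
Reagents that add atoms: none
Why: Thermal aromatic Claisen rearrangement ([3,3] sigmatropic shift) of the aryl prenyl ether transfers the allyl unit with inversion, hence as the 1,1-dimethylallyl group, to an ortho carbon, and C8 is expected to be preferred over C6 because the C7–C8 bond of the benzopyranone has the higher double-bond character, with tautomerisation of the dienone restoring ring A.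

Step 10
Reactants: 15 5,7-dihydroxy-3-(methoxymethoxy)-8-(2-methylbut-3-en-2-yl)-2-[3,4-bis(methoxymethoxy)-5-(3-methylbut-2-enyl)phenyl]chromen-4-one
Product: 16 3,5,7-trihydroxy-2-[3,4-dihydroxy-5-(3-methylbut-2-enyl)phenyl]-8-(2-methylbut-3-en-2-yl)chromen-4-one
Conditions: HCl (dry, about 1 M in MeOH), 40 °C
Reagents that add atoms: none
Why: Acid-catalysed acetal exchange with methanol should remove the three MOM groups as dimethoxymethane under dilute, mild conditions chosen so that neither the prenyl group next to the 4'-OH nor the 1,1-dimethylallyl group next to the 7-OH is protonated and cyclised.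

**Compound list**

1 | methyl 3-bromo-4,5-dihydroxybenzoate | COC(=O)c1cc(O)c(O)c(Br)c1 | starting material
2 | methyl 3-bromo-4,5-bis(methoxymethoxy)benzoate | COC(=O)c1cc(OCOC)c(OCOC)c(Br)c1 | intermediate
3 | 1-bromo-3-methylbut-2-ene (prenyl bromide) | CC(C)=CCBr | starting material
4 | 3-methylbut-2-enylzinc bromide (prenylzinc bromide) | CC(C)=CC[Zn]Br | intermediate
5 | methyl 3,4-bis(methoxymethoxy)-5-(3-methylbut-2-enyl)benzoate | COC(=O)c1cc(OCOC)c(OCOC)c(CC=C(C)C)c1 | intermediate
6 | N-methoxy-N-methyl-3,4-bis(methoxymethoxy)-5-(3-methylbut-2-enyl)benzamide | CON(C)C(=O)c1cc(OCOC)c(OCOC)c(CC=C(C)C)c1 | intermediate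
7 | 1-[3,4-bis(methoxymethoxy)-5-(3-methylbut-2-enyl)phenyl]-2-(methoxymethoxy)ethanone | COCOCC(=O)c1cc(OCOC)c(OCOC)c(CC=C(C)C)c1 | intermediate
8 | 2,4,6-trifluorobenzoyl chloride | O=C(Cl)c1c(F)cc(F)cc1F | starting material
9 | 1-[3,4-bis(methoxymethoxy)-5-(3-methylbut-2-enyl)phenyl]-2-(methoxymethoxy)-3-(2,4,6-trifluorophenyl)propane-1,3-dione (keto form, C2 racemic and labile) | O=C(c1c(F)cc(F)cc1F)C(OCOC)C(=O)c1cc(OCOC)c(OCOC)c(CC=C(C)C)c1 | intermediate
10 | 5,7-difluoro-3-(methoxymethoxy)-2-[3,4-bis(methoxymethoxy)-5-(3-methylbut-2-enyl)phenyl]chromen-4-one | Fc1cc(F)c2c(=O)c(OCOC)c(-c3cc(OCOC)c(OCOC)c(CC=C(C)C)c3)oc2c1 | intermediate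
11 | 3-methylbut-2-en-1-ol | CC(C)=CCO | starting material
12 | 5-fluoro-3-(methoxymethoxy)-7-(3-methylbut-2-enyloxy)-2-[3,4-bis(methoxymethoxy)-5-(3-methylbut-2-enyl)phenyl]chromen-4-one | CC(C)=CCOc1cc(F)c2c(=O)c(OCOC)c(-c3cc(OCOC)c(OCOC)c(CC=C(C)C)c3)oc2c1 | intermediate
13 | 3-(methoxymethoxy)-5-[2-(methylsulfonyl)ethoxy]-7-(3-methylbut-2-enyloxy)-2-[3,4-bis(methoxymethoxy)-5-(3-methylbut-2-enyl)phenyl]chromen-4-one | CC(C)=CCOc1cc(OCCS(C)(=O)=O)c2c(=O)c(OCOC)c(-c3cc(OCOC)c(OCOC)c(CC=C(C)C)c3)oc2c1 | intermediate
14 | 5-hydroxy-3-(methoxymethoxy)-7-(3-methylbut-2-enyloxy)-2-[3,4-bis(methoxymethoxy)-5-(3-methylbut-2-enyl)phenyl]chromen-4-one | CC(C)=CCOc1cc(O)c2c(=O)c(OCOC)c(-c3cc(OCOC)c(OCOC)c(CC=C(C)C)c3)oc2c1 | intermediate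
15 | 5,7-dihydroxy-3-(methoxymethoxy)-8-(2-methylbut-3-en-2-yl)-2-[3,4-bis(methoxymethoxy)-5-(3-methylbut-2-enyl)phenyl]chromen-4-one | C=CC(C)(C)c1c(O)cc(O)c2c(=O)c(OCOC)c(-c3cc(OCOC)c(OCOC)c(CC=C(C)C)c3)oc12 | intermediate
16 | 3,5,7-trihydroxy-2-[3,4-dihydroxy-5-(3-methylbut-2-enyl)phenyl]-8-(2-methylbut-3-en-2-yl)chromen-4-one | C=CC(C)(C)c1c(O)cc(O)c2c(=O)c(O)c(-c3cc(O)c(O)c(CC=C(C)C)c3)oc12 | target

**Step count**

Total: 10 steps. Longest linear sequence: 10 steps (1 → 16); compounds 3, 8 and 11 enter as purchased side inputs.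

**Steps most likely to fail**

Step 7. The alkoxide may attack the C5 fluorine by cation-bridged ortho delivery, substitute twice, or add at C2 and open ring C. The fallback sets out from 10 and comes back at 14, replacing steps 7 and 8. Compound 10 is heated with excess sodium allyloxide (allyl alcohol, NaH, DMF, 60 °C), so that both fluorines are exchanged and no site selection is needed, giving 5,7-bis(allyloxy)-3-(methoxymethoxy)-2-[3,4-bis(methoxymethoxy)-5-(3-methylbut-2-enyl)phenyl]chromen-4-one F1. Both allyl ethers are then removed with Pd(PPh3)4 and morpholine in THF, which does not touch the C-bound prenyl group, to give 5,7-dihydroxy-3-(methoxymethoxy)-2-[3,4-bis(methoxymethoxy)-5-(3-methylbut-2-enyl)phenyl]chromen-4-one F2. Alkylation of F2 with prenyl bromide 3 and K2CO3 in acetone is expected to occur only at the 7-OH, the 5-OH being held in a hydrogen bond to the C4 carbonyl, and leads to 14.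

Step 9. The allyl unit may migrate to C6 in competition with C8, and at the temperature needed the product may react on by closure of the 7-OH onto the new vinyl group or by abnormal Claisen rearrangement. The fallback sets out from 14 and comes back at the target 16. The chelated 5-OH, which activates C6, is first capped (NaH, MOMCl, DMF) to give 3,5-bis(methoxymethoxy)-7-(3-methylbut-2-enyloxy)-2-[3,4-bis(methoxymethoxy)-5-(3-methylbut-2-enyl)phenyl]chromen-4-one F3. With the 5-oxygen alkylated, substitution of the 5,7-dioxygenated chromone is directed to C8, and rearrangement in PhNEt2 should give 7-hydroxy-3,5-bis(methoxymethoxy)-8-(2-methylbut-3-en-2-yl)-2-[3,4-bis(methoxymethoxy)-5-(3-methylbut-2-enyl)phenyl]chromen-4-one F4. The four MOM groups of F4 are then removed under the conditions of step 10 to give 16.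

Step 5. The enolate may be acylated on oxygen, and the amide base may consume the acid chloride or trigger early fluoride displacement. The fallback sets out from 7 and comes back at 9. The lithium enolate of 7 (LiN(SiMe3)2, THF, −78 °C) is added to 2,4,6-trifluorobenzaldehyde in an aldol reaction, where only carbon attack is productive, giving 1-[3,4-bis(methoxymethoxy)-5-(3-methylbut-2-enyl)phenyl]-3-hydroxy-2-(methoxymethoxy)-3-(2,4,6-trifluorophenyl)propan-1-one F5 as a diastereomer mixture. Oxidation of F5 with Dess–Martin periodinane in CH2Cl2 removes both stereocentres' consequences and gives diketone 9.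

**Further compounds**

F1 | step 7 | 5,7-bis(allyloxy)-3-(methoxymethoxy)-2-[3,4-bis(methoxymethoxy)-5-(3-methylbut-2-enyl)phenyl]chromen-4-one | C=CCOc1cc(OCC=C)c2c(=O)c(OCOC)c(-c3cc(OCOC)c(OCOC)c(CC=C(C)C)c3)oc2c1
F2 | step 7 | 5,7-dihydroxy-3-(methoxymethoxy)-2-[3,4-bis(methoxymethoxy)-5-(3-methylbut-2-enyl)phenyl]chromen-4-one | Oc1cc(O)c2c(=O)c(OCOC)c(-c3cc(OCOC)c(OCOC)c(CC=C(C)C)c3)oc2c1
F3 | step 9 | 3,5-bis(methoxymethoxy)-7-(3-methylbut-2-enyloxy)-2-[3,4-bis(methoxymethoxy)-5-(3-methylbut-2-enyl)phenyl]chromen-4-one | CC(C)=CCOc1cc(OCOC)c2c(=O)c(OCOC)c(-c3cc(OCOC)c(OCOC)c(CC=C(C)C)c3)oc2c1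
F4 | step 9 | 7-hydroxy-3,5-bis(methoxymethoxy)-8-(2-methylbut-3-en-2-yl)-2-[3,4-bis(methoxymethoxy)-5-(3-methylbut-2-enyl)phenyl]chromen-4-one | C=CC(C)(C)c1c(O)cc(OCOC)c2c(=O)c(OCOC)c(-c3cc(OCOC)c(OCOC)c(CC=C(C)C)c3)oc12
F5 | step 5 | 1-[3,4-bis(methoxymethoxy)-5-(3-methylbut-2-enyl)phenyl]-3-hydroxy-2-(methoxymethoxy)-3-(2,4,6-trifluorophenyl)propan-1-one (racemic, diastereomer mixture) | OC(c1c(F)cc(F)cc1F)C(OCOC)C(=O)c1cc(OCOC)c(OCOC)c(CC=C(C)C)c1
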